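**Strategy**

Perlatolic acid is cut at the depside ester into two 6-pentylresorcylate rings, and both come from one arene. The route rests on exchanging the ring oxygen of a 2-pyrone for carbon: ring B C1, the carboxyl-bearing atom flanked by C2–OH and the pentyl-bearing C6, takes the place that O1 holds in 4-(benzyloxy)-6-pentyl-2-pyrone between the lactone carbonyl and C6. In one operation lithio tert-butyl acetate forms the C1–C2 bond by opening the lactone and the C1–C6 bond by aldol closure onto the unmasked pentyl ketone, which delivers the protected ring B benzoate. Debenzylation gives the coupling phenol; its 4-O-methyl ether, after acidolysis, is the ring A acid.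

Key step: step 3

Remark on the chemistry: the debenzylated ring B ester is divided into two portions, one carried on to the ring A acid and one kept as the phenol partner of the coupling.

**Route**

Step 1
Reactants: 1 4-hydroxy-6-methyl-2H-pyran-2-one; 2 1-bromobutane
Product: 4 4-hydroxy-6-pentyl-2H-pyran-2-one, via dilithium dianion 3 (not isolated)
Conditions: LiN(iPr)2 (2.2 equiv), THF–DMPU, −78 °C; 2 (1.1 equiv), −78 → 0 °C; aq. HCl
Reagents that add atoms: 1-bromobutane (2), CCCCBr
Why: Two equivalents of amide base remove the 4-OH proton and then a proton of the C6 methyl, and the resulting carbanion, the most basic site of the vinylogous dianion, should be alkylated by the primary bromide in an SN2 reaction (γ-alkylation of a 1,3-dicarbonyl-type dianion), which extends the methyl to pentyl.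

Step 2
Reactants: 4 4-hydroxy-6-pentyl-2H-pyran-2-one; 5 benzyl bromide
Product: 6 4-(benzyloxy)-6-pentyl-2H-pyran-2-one
Conditions: 5 (1.1 equiv), K2CO3, DMF, rt → 50 °C
Reagents that add atoms: benzyl bromide (5), BrCc1ccccc1
Why: Williamson O-alkylation, in which the acidic vinylogous carboxylic acid is deprotonated by K2CO3 and its potassium salt in a polar aprotic solvent should react with the benzylic bromide at O4 to give the 4-alkoxy-2-pyrone.

Step 3
Reactants: 6 4-(benzyloxy)-6-pentyl-2H-pyran-2-one; 7 tert-butyl acetate
Product: 10 tert-butyl 4-(benzyloxy)-2-hydroxy-6-pentylbenzoate, via open-chain keto ester 8 (not isolated), via cyclic aldol 9 (not isolated)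
Conditions: 7 and LiN(iPr)2 (2.5 equiv each), THF, −78 °C; 6, −78 → 0 °C; AcOH (1.5 equiv), rt; aq. AcOH work-up
Reagents that add atoms: tert-butyl acetate (7), CC(=O)OC(C)(C)C
Why: The ester enolate adds to the lactone carbonyl of 6 in a Claisen-type acyl substitution, and collapse of the tetrahedral adduct ejects the ring oxygen as the C6 enolate, so the ring opens to the β-keto ester 8 (ring B C1–C2 bond made) with the pentyl ketone unmasked and the enol ether double bond still holding the two chain ends cis. Once acetic acid has protonated the ketone enolate, the doubly activated methylene of 8 adds to the pentyl ketone in a 6-(enolexo)-exo-trig aldol, counted through the ester-enolate form of the delocalised anion (ring B C1–C6 bond, giving 9), and loss of water followed by enolisation of the C2 carbonyl should deliver the hydrogen-bonded phenol 10 with O4 still benzylated. The closest known reaction type is the attack of carbanions on the lactone carbonyl of 4-alkoxy-2-pyrones with aldol or Claisen reclosure to phenols, together with the aldol aromatisation of 3,5,7-triketo esters to resorcylates. No stereocentre is created in 10; the two centres of 9 form without control and are erased on aromatisation. The step needs carbonyl attack rather than conjugate addition at pyrone C4 or C6 or proton abstraction from the pentyl α-methylene, and the hard lithium enolate at −78 °C, the alkyl-blocked C6 and the 4-alkoxy donor, which lowers the electrophilicity of C4 and C6, should secure it. It also needs aldol rather than Claisen reclosure, which the poorly electrophilic tert-butyl ester and the buffered, mono-anionic stage favour.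

Step 4
Reactants: 10 tert-butyl 4-(benzyloxy)-2-hydroxy-6-pentylbenzoate
Product: 11 tert-butyl 2,4-dihydroxy-6-pentylbenzoate
Conditions: H2 (1 atm), 10% Pd/C, EtOAc, rt
Reagents that add atoms: none
Why: Hydrogenolysis of the benzyl aryl ether on palladium should free the 4-OH while the tert-butyl ester, the arene and the chelated 2-OH are untouched.

Step 5
Reactants: 11 tert-butyl 2,4-dihydroxy-6-pentylbenzoate (first portion); 12 iodomethane
Product: 13 tert-butyl 2-hydroxy-4-methoxy-6-pentylbenzoate
Conditions: 12 (1.05 equiv), K2CO3, acetone, rt → 40 °C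
Reagents that add atoms: iodomethane (12), CI
Why: Williamson methylation, in which the 4-OH is the more acidic, unhindered phenol whereas the 2-OH is tied up in a hydrogen bond to the ester carbonyl, so one equivalent of iodomethane should alkylate O4 only.

Step 6
Reactants: 13 tert-butyl 2-hydroxy-4-methoxy-6-pentylbenzoate
Product: 14 2-hydroxy-4-methoxy-6-pentylbenzoic acid
Conditions: CF3CO2H, Et3SiH, CH2Cl2, 0 °C
Reagents that add atoms: none
Why: Acidolysis of the tert-butyl ester by alkyl–oxygen cleavage (AAL1) releases the tert-butyl cation, which the silane should reduce to isobutane before it can alkylate the electron-rich ring, while the low temperature guards the hydroxy acid against protodecarboxylation and the aryl methyl ether is stable.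

Step 7
Reactants: 14 2-hydroxy-4-methoxy-6-pentylbenzoic acid; 11 tert-butyl 2,4-dihydroxy-6-pentylbenzoate (second portion)
Product: 15 tert-butyl 2-hydroxy-4-[(2-hydroxy-4-methoxy-6-pentylbenzoyl)oxy]-6-pentylbenzoate
Conditions: DCC (1.1 equiv), toluene, rt
Reagents that add atoms: none
Why: Carbodiimide esterification (Steglich-type, run without DMAP), in which the O-acylisourea of 14 should be captured by the only unchelated phenol present, the 4-OH of 11, since the 2-OH of each partner is hydrogen-bonded to its neighbouring carbonyl, which is the usual selectivity of depside couplings.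

Step 8
Reactants: 15 tert-butyl 2-hydroxy-4-[(2-hydroxy-4-methoxy-6-pentylbenzoyl)oxy]-6-pentylbenzoate
Product: 16 perlatolic acid
Conditions: CF3CO2H, Et3SiH, CH2Cl2, 0 °C → rt
Reagents that add atoms: none
Why: The same AAL1 acidolysis with silane trapping should remove the tert-butyl group, while the aryl ester linkage of the depside and the methyl ether, which have no stabilised alkyl cation to lose, survive cold trifluoroacetic acid.

**Compound list**

1 | 4-hydroxy-6-methyl-2H-pyran-2-one | CC1=CC(O)=CC(=O)O1 | starting material
2 | 1-bromobutane | CCCCBr | starting material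
3 | dilithium dianion of 1 (4-oxide and C6 methylide; not isolated) | [Li+].[Li+].[CH2-]C1=CC([O-])=CC(=O)O1 | intermediate
4 | 4-hydroxy-6-pentyl-2H-pyran-2-one | CCCCCC1=CC(O)=CC(=O)O1 | intermediate
5 | benzyl bromide | BrCc1ccccc1 | starting material
6 | 4-(benzyloxy)-6-pentyl-2H-pyran-2-one | CCCCCC1=CC(OCc2ccccc2)=CC(=O)O1 | intermediate
7 | tert-butyl acetate | CC(=O)OC(C)(C)C | starting material
8 | tert-butyl (4E)-5-(benzyloxy)-3,7-dioxododec-4-enoate (C3 and C6 cis across the double bond; present as its lithium enolate; not isolated) | CCCCCC(=O)C/C(OCc1ccccc1)=C\C(=O)CC(=O)OC(C)(C)C | intermediate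
9 | tert-butyl 4-(benzyloxy)-6-hydroxy-2-oxo-6-pentylcyclohex-3-ene-1-carboxylate (C1 and C6 unset, racemic diastereomer mixture; not isolated) | CCCCCC1(O)CC(OCc2ccccc2)=CC(=O)C1C(=O)OC(C)(C)C | intermediate
10 | tert-butyl 4-(benzyloxy)-2-hydroxy-6-pentylbenzoate | CCCCCc1cc(OCc2ccccc2)cc(O)c1C(=O)OC(C)(C)C | intermediate
11 | tert-butyl 2,4-dihydroxy-6-pentylbenzoate | CCCCCc1cc(O)cc(O)c1C(=O)OC(C)(C)C | intermediate
12 | iodomethane | CI | starting material
13 | tert-butyl 2-hydroxy-4-methoxy-6-pentylbenzoate | CCCCCc1cc(OC)cc(O)c1C(=O)OC(C)(C)C | intermediate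
14 | 2-hydroxy-4-methoxy-6-pentylbenzoic acid | CCCCCc1cc(OC)cc(O)c1C(=O)O | intermediate
15 | tert-butyl 2-hydroxy-4-[(2-hydroxy-4-methoxy-6-pentylbenzoyl)oxy]-6-pentylbenzoate | CCCCCc1cc(OC(=O)c2c(O)cc(OC)cc2CCCCC)cc(O)c1C(=O)OC(C)(C)C | intermediate
16 | perlatolic acid, 2-hydroxy-4-[(2-hydroxy-4-methoxy-6-pentylbenzoyl)oxy]-6-pentylbenzoic acid (no stereocentres) | CCCCCc1cc(OC(=O)c2c(O)cc(OC)cc2CCCCC)cc(O)c1C(=O)O | target

**Step count**

Total steps: 8. Longest linear sequence: 8 steps (1 → 4 → 6 → 10 → 11 → 13 → 14 → 15 → 16), because 11 feeds both rings.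

**Steps most likely to fail**

Step 3. The basic enolate may abstract a proton from the pentyl α-methylene of the pyrone instead of adding, or add conjugately at C6. The opened chain may also reclose by C-acylation at the ester rather than by aldol, or the aldol may stall before dehydration. The fallback builds the triketide without any pyrone; it sets out from 2 and returns at 11, so steps 2 to 4 are bypassed. The dianion of pentane-2,4-dione (2 LiN(iPr)2, THF) is alkylated at a terminal methyl with 2 to give nonane-2,4-dione F1. The dianion of F1 is acetylated at its methyl terminus with N-methoxy-N-methylacetamide to give undecane-2,4,6-trione F2. The trianion of F2 (3 LiN(iPr)2, THF) is carboxylated at the terminal methyl with CO2 to give 3,5,7-trioxododecanoic acid F3. In acetate buffer at pH 5, F3 should close by the same C2-to-C7 aldol and aromatise to olivetolic acid F4 (2,4-dihydroxy-6-pentylbenzoic acid). tert-Butyl 2,2,2-trichloroacetimidate in CH2Cl2 at rt should then esterify the carboxyl group alone and give 11.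

Step 7. The O-acylisourea may rearrange to the N-acylurea faster than the weakly nucleophilic phenol captures it, the unprotected hydroxy acid may esterify itself, or a chelated 2-OH may be acylated as well. The fallback masks the ring A phenol; it sets out from 13 and returns at 15. The 2-OH of 13 is benzylated (5, K2CO3, DMF, 60 °C) to tert-butyl 2-(benzyloxy)-4-methoxy-6-pentylbenzoate F5. Acidolysis as in step 6 gives 2-(benzyloxy)-4-methoxy-6-pentylbenzoic acid F6. This acid, which has no free phenol left, is coupled with 11 (DCC, catalytic DMAP, CH2Cl2) to give tert-butyl 4-{[2-(benzyloxy)-4-methoxy-6-pentylbenzoyl]oxy}-2-hydroxy-6-pentylbenzoate F7. Hydrogenolysis (H2, Pd/C, EtOAc) then removes the benzyl ether and gives 15.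

Step 6. Acidolysis may be accompanied by protodecarboxylation of the electron-rich hydroxy acid or by Friedel–Crafts tert-butylation of its ring. The fallback frees the ring A acid under neutral conditions; it sets out from 4 and returns at 14. Compound 4 is O-methylated (dimethyl sulfate, K2CO3, acetone) to 4-methoxy-6-pentyl-2H-pyran-2-one F8. The oxygen-for-carbon swap of step 3 is repeated on F8 with the lithium enolate of benzyl acetate to give benzyl 2-hydroxy-4-methoxy-6-pentylbenzoate F9. Hydrogenolysis (H2, Pd/C, EtOAc) then gives 14.

**Further compounds**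

F1 | step 3 | nonane-2,4-dione | CCCCCC(=O)CC(C)=O
F2 | step 3 | undecane-2,4,6-trione | CCCCCC(=O)CC(=O)CC(C)=O
F3 | step 3 | 3,5,7-trioxododecanoic acid | CCCCCC(=O)CC(=O)CC(=O)CC(=O)O
F4 | step 3 | olivetolic acid (2,4-dihydroxy-6-pentylbenzoic acid) | CCCCCc1cc(O)cc(O)c1C(=O)O
F5 | step 7 | tert-butyl 2-(benzyloxy)-4-methoxy-6-pentylbenzoate | CCCCCc1cc(OC)cc(OCc2ccccc2)c1C(=O)OC(C)(C)C
F6 | step 7 | 2-(benzyloxy)-4-methoxy-6-pentylbenzoic acid | CCCCCc1cc(OC)cc(OCc2ccccc2)c1C(=O)O
F7 | step 7 | tert-butyl 4-{[2-(benzyloxy)-4-methoxy-6-pentylbenzoyl]oxy}-2-hydroxy-6-pentylbenzoate | CCCCCc1cc(OC(=O)c2c(OCc3ccccc3)cc(OC)cc2CCCCC)cc(O)c1C(=O)OC(C)(C)C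
F8 | step 6 | 4-methoxy-6-pentyl-2H-pyran-2-one | CCCCCC1=CC(OC)=CC(=O)O1
F9 | step 6 | benzyl 2-hydroxy-4-methoxy-6-pentylbenzoate | CCCCCc1cc(OC)cc(O)c1C(=O)OCc2ccccc2
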